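**Retrosynthetic overview**
- Feature: in the target, (2R,3R)-7-O-prenyl-3'-O-methyltaxifolin, ring A (C4a, C5, C6, C7, C8, C8a) meets ring C only along the C4a–C8a bond. That bond is the enone C=C (C5=C6) of a 2,3-dihydro-4H-pyran-4-one, and O-5 and O-7 sit where C1 and C3 of a 1,1,3-trioxygenated butadiene would place them.
- End game: remove the O-3 and O-4' acetates and the O-7 prenyl ether, back to a 5,7-dihydroxychromanone diacetate.
- Key disconnection: C4a–C5 and C8–C8a. Ring A leaves as 1-methoxy-1,3-bis(trimethylsilyloxy)buta-1,3-diene, and a 5-phenylsulfinyl dihydropyranone remains that already holds ring B, ring C, C2 and C3. PhSOH and MeOH are the two molecules lost on aromatization.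
- Pyranone: sulfur at C5 by sulfenylation and oxidation, O-3 by trans-selective α'-acetoxylation, ring C and C2 by a catalytic asymmetric hetero-Diels–Alder reaction of vanillin acetate.
- Ring order: B (bought), C (step 1), A (step 7).

Key step: step 7

Assumption: the (S)-BINOL/Ti(OiPr)4 catalyst is taken to open the Si face of an aromatic aldehyde to the diene, as it does to allyl and enol silane nucleophiles; both ligand antipodes are commercial.

Numbering: flavonoid numbering (O1, C2, C3, C4, C4a, C5–C8, C8a) is used for the bicyclic compounds. C5 and C6 of the monocyclic pyranones become C4a and C8a.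

Protecting groups: O-3 is carried as the acetate that the oxygenation step installs, and O-4' as the acetate already on the bought aldehyde. Both are activated esters that exchange in cold methanol. A secondary benzoate would need longer base contact than a dihydroflavonol tolerates. Acid-labile or hydrogenolysable groups would endanger the prenyl ether.

**Step 1**
Reactants: 1 vanillin acetate (4-formyl-2-methoxyphenyl acetate); 2 (E)-1-methoxy-3-(trimethylsilyloxy)buta-1,3-diene
Product: 4 (S)-2-(4-acetoxy-3-methoxyphenyl)-2,3-dihydro-4H-pyran-4-one, via silylated aldol adduct 3 (not isolated)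
Conditions: (S)-BINOL (20 mol %), Ti(OiPr)4 (10 mol %), 4 Å MS, Et2O, −20 °C; then TFA, CH2Cl2, 0 °C
Reagents that add atoms: none
Why: Catalytic asymmetric hetero-Diels–Alder reaction in its Mukaiyama aldol–cyclization form, in which the aldehyde bound to the (S)-BINOL/Ti(OiPr)4 catalyst offers its Si face to C4 of the diene and so sets C2 (S here, the same spatial arrangement as 2R in the target), after which TFA closes ring C by 6-endo oxa-Michael addition with loss of methanol under conditions the aryl acetate tolerates.

**Step 2**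
Reactants: 4 (S)-2-(4-acetoxy-3-methoxyphenyl)-2,3-dihydro-4H-pyran-4-one
Product: 5 (2R,3R)-3-acetoxy-2-(4-acetoxy-3-methoxyphenyl)-2,3-dihydro-4H-pyran-4-one (2,3-trans)
Conditions: Mn(OAc)3 (anhydrous, 4 equiv), benzene, reflux (Dean–Stark)
Reagents that add atoms: manganese triacetate, CC(=O)[O-].CC(=O)[O-].CC(=O)[O-].[Mn+3]
Why: α'-Acetoxylation of an enone with manganese triacetate, a reaction established on 2-substituted 2,3-dihydropyran-4-ones, in which the manganese enolate formed in the slow step is oxidised at once and acetate reaches C3 on the face away from the C2 aryl group, giving the diequatorial and also thermodynamically preferred 2,3-trans acetate without any base that could open the ring by β-elimination of O1.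

**Step 3**
Reactants: 5 (2R,3R)-3-acetoxy-2-(4-acetoxy-3-methoxyphenyl)-2,3-dihydro-4H-pyran-4-one
Product: 7 (2R,3R)-3-acetoxy-2-(4-acetoxy-3-methoxyphenyl)-5-(phenylthio)-2,3-dihydro-4H-pyran-4-one, via 6-chloro-5-phenylthio adduct 6 (not isolated)
Conditions: PhSCl (1.1 equiv), CH2Cl2, −78 → 0 °C; then Et3N, 0 °C
Reagents that add atoms: benzenesulfenyl chloride, ClSc1ccccc1
Why: Electrophilic α-sulfenylation of a vinylogous ester by addition–elimination, in which C5, the nucleophilic carbon of the O1–C6=C5 enol ether, attacks sulfur, chloride caps the oxocarbenium ion at C6 and Et3N removes the now acidic H-5 with loss of chloride, while the acetoxy-deactivated guaiacyl ring and both stereocentres are left alone.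

**Step 4**
Reactants: 7 (2R,3R)-3-acetoxy-2-(4-acetoxy-3-methoxyphenyl)-5-(phenylthio)-2,3-dihydro-4H-pyran-4-one
Product: 8 (2R,3R)-3-acetoxy-2-(4-acetoxy-3-methoxyphenyl)-5-(phenylsulfinyl)-2,3-dihydro-4H-pyran-4-one (both sulfoxide epimers, used together)
Conditions: mCPBA (1.0 equiv), CH2Cl2, −78 → −20 °C
Reagents that add atoms: 3-chloroperoxybenzoic acid, OOC(=O)c1cccc(Cl)c1
Why: Chemoselective sulfide-to-sulfoxide oxidation with one equivalent of peracid at low temperature, sulfur being far more nucleophilic than the electron-poor C5=C6 bond, and the new sulfur stereocentre needs no control because it is expelled in step 7.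

**Step 5**
Reactants: 9 methyl acetoacetate
Product: 10 methyl 3-(trimethylsilyloxy)but-2-enoate (E/Z mixture)
Conditions: TMSCl, Et3N, hexane, rt
Reagents that add atoms: chlorotrimethylsilane, C[Si](C)(C)Cl
Why: O-Silylation of the enol of a β-keto ester under soft enolization, where the double-bond geometry is of no consequence because that bond becomes the central single bond of the diene.

**Step 6**
Reactants: 10 methyl 3-(trimethylsilyloxy)but-2-enoate
Product: 11 1-methoxy-1,3-bis(trimethylsilyloxy)buta-1,3-diene
Conditions: LDA, THF, −78 °C; then TMSCl, −78 → 0 °C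
Reagents that add atoms: chlorotrimethylsilane, C[Si](C)(C)Cl
Why: Kinetic γ-deprotonation of the silyloxy crotonate and O-silylation of the resulting dienolate, the standard preparation of this ketene-acetal diene, which is used directly after removal of salts because it is moisture sensitive.

**Step 7**
Reactants: 8 (2R,3R)-3-acetoxy-2-(4-acetoxy-3-methoxyphenyl)-5-(phenylsulfinyl)-2,3-dihydro-4H-pyran-4-one; 11 1-methoxy-1,3-bis(trimethylsilyloxy)buta-1,3-diene
Product: 14 (2R,3R)-3-acetoxy-2-(4-acetoxy-3-methoxyphenyl)-5,7-dihydroxychroman-4-one, via Diels–Alder cycloadduct 12 (not isolated), via 5,7-bis(trimethylsilyl) ether 13 (not isolated)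
Conditions: 11 (3 equiv), toluene (1 M), rt → 90 °C; then 1 M HCl, THF, 0 °C → rt
Reagents that add atoms: none
Why: Proposed new method: the sulfinyl group on C4a, working in the same direction as the C4 ketone, lowers the LUMO of the C4a=C8a enol-ether bond far enough for the very electron-rich diene 11 to add across it, CH2 terminus to C8a and ketene-acetal carbon to C4a, so that ring A is closed by an intermolecular suprafacial [4+2] cycloaddition (concerted but strongly asynchronous, at the limit a Michael addition followed by ring closure) that forms C8–C8a and C4a–C5 and gives the cis-fused adduct 12. In 12 the sulfinyl group and H-8a are cis, so thermal syn elimination of benzenesulfenic acid restores C4a=C8a, 1,4-loss of methanol (OMe from C5, H from C8) aromatizes the ring to 13, and dilute acid frees the two phenols of 14. The closest known reactions are the aromatizing cycloadditions of 1,1,3-trioxygenated butadienes with halo- and sulfinylquinones and those of 1-alkoxy-3-silyloxybutadienes with 3-sulfinyl- and 3-acylchromones, which lead to xanthones, whereas a monocyclic 2,3-dihydropyran-4-one has not been used as the two-carbon partner. No lasting stereocentre is created, since C4a, C5 and C8a of 12 all become sp2 and sulfur is expelled, so neither the facial selectivity nor the sulfoxide epimer matters, and C2 and C3 are spectators in a base-free medium. The selectivity that is needed is regiochemical (5,7- against 6,8-dioxygenation) and is secured by the match of the largest HOMO coefficient, at the CH2 terminus of 11, with the largest LUMO coefficient, at C8a, the carbon β to both ketone and sulfoxide. Lewis acids are left out so that neither silylation of the sulfoxide oxygen nor Michael addition with β-elimination of O1 overtakes the cycloaddition, and the excess of 11 traps the sulfenic acid by silyl transfer.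

**Step 8**
Reactants: 14 (2R,3R)-3-acetoxy-2-(4-acetoxy-3-methoxyphenyl)-5,7-dihydroxychroman-4-one; 15 3-methylbut-2-en-1-ol (prenyl alcohol)
Product: 16 (2R,3R)-3-acetoxy-2-(4-acetoxy-3-methoxyphenyl)-5-hydroxy-7-(3-methylbut-2-enyloxy)chroman-4-one
Conditions: 15 (1.05 equiv), PPh3, DIAD, THF, 0 °C → rt
Reagents that add atoms: none
Why: Mitsunobu etherification, which selects the most acidic free hydroxyl, so that 7-OH reacts while 5-OH stays locked in its hydrogen bond to the C4 carbonyl, SN2 attack on the primary alkoxyphosphonium salt keeps the prenyl group unrearranged, and the neutral medium spares both acetates and the enolizable C3–H.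

**Step 9**
Reactants: 16 (2R,3R)-3-acetoxy-2-(4-acetoxy-3-methoxyphenyl)-5-hydroxy-7-(3-methylbut-2-enyloxy)chroman-4-one
Product: 17 (2R,3R)-3,5-dihydroxy-2-(4-hydroxy-3-methoxyphenyl)-7-(3-methylbut-2-enyloxy)chroman-4-one (target)
Conditions: K2CO3 (2.2 equiv), degassed MeOH, 0 °C, Ar; then pH 5 buffer
Reagents that add atoms: none
Why: Base-promoted transesterification in which the aryl acetate and the α-keto secondary acetate, both activated esters, should exchange at 0 °C faster than C3 enolizes or ring C opens, with oxygen excluded to prevent dehydrogenation to the flavonol, the prenyl ether inert to base, and any C3 equilibration leading only to the desired trans isomer.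

**Compound list**
1 | vanillin acetate (4-formyl-2-methoxyphenyl acetate) | CC(=O)Oc1ccc(C=O)cc1OC | starting material
2 | (E)-1-methoxy-3-(trimethylsilyloxy)buta-1,3-diene | CO/C=C/C(=C)O[Si](C)(C)C | starting material
3 | (S,E)-5-(4-acetoxy-3-methoxyphenyl)-1-methoxy-5-(trimethylsilyloxy)pent-1-en-3-one | COc1cc([C@H](CC(=O)/C=C/OC)O[Si](C)(C)C)ccc1OC(C)=O | intermediate
4 | (S)-2-(4-acetoxy-3-methoxyphenyl)-2,3-dihydro-4H-pyran-4-one | COc1cc([C@H]2OC=CC(=O)C2)ccc1OC(C)=O | intermediate
5 | (2R,3R)-3-acetoxy-2-(4-acetoxy-3-methoxyphenyl)-2,3-dihydro-4H-pyran-4-one | COc1cc([C@H]2OC=CC(=O)[C@@H]2OC(C)=O)ccc1OC(C)=O | intermediate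
6 | (2R,3R)-3-acetoxy-2-(4-acetoxy-3-methoxyphenyl)-6-chloro-5-(phenylthio)tetrahydro-4H-pyran-4-one (C5 and C6 transient, not assigned) | COc1cc([C@H]2OC(Cl)C(Sc3ccccc3)C(=O)[C@@H]2OC(C)=O)ccc1OC(C)=O | intermediate
7 | (2R,3R)-3-acetoxy-2-(4-acetoxy-3-methoxyphenyl)-5-(phenylthio)-2,3-dihydro-4H-pyran-4-one | COc1cc([C@H]2OC=C(Sc3ccccc3)C(=O)[C@@H]2OC(C)=O)ccc1OC(C)=O | intermediate
8 | (2R,3R)-3-acetoxy-2-(4-acetoxy-3-methoxyphenyl)-5-(phenylsulfinyl)-2,3-dihydro-4H-pyran-4-one (both epimers at sulfur) | COc1cc([C@H]2OC=C(S(=O)c3ccccc3)C(=O)[C@@H]2OC(C)=O)ccc1OC(C)=O | intermediate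
9 | methyl acetoacetate | COC(=O)CC(C)=O | starting material
10 | methyl 3-(trimethylsilyloxy)but-2-enoate (E/Z mixture) | COC(=O)C=C(C)O[Si](C)(C)C | intermediate
11 | 1-methoxy-1,3-bis(trimethylsilyloxy)buta-1,3-diene | C=C(O[Si](C)(C)C)/C=C(\OC)O[Si](C)(C)C | intermediate
12 | (2R,3R)-3-acetoxy-2-(4-acetoxy-3-methoxyphenyl)-5-methoxy-4a-(phenylsulfinyl)-5,7-bis(trimethylsilyloxy)-2,3,4a,5,8,8a-hexahydro-4H-chromen-4-one (cis-fused; C4a, C5, C8a and S transient, not assigned) | COc1cc([C@H]2OC3CC(O[Si](C)(C)C)=CC(OC)(O[Si](C)(C)C)C3(S(=O)c4ccccc4)C(=O)[C@@H]2OC(C)=O)ccc1OC(C)=O | intermediate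
13 | (2R,3R)-3-acetoxy-2-(4-acetoxy-3-methoxyphenyl)-5,7-bis(trimethylsilyloxy)chroman-4-one | COc1cc([C@H]2Oc3cc(O[Si](C)(C)C)cc(O[Si](C)(C)C)c3C(=O)[C@@H]2OC(C)=O)ccc1OC(C)=O | intermediate
14 | (2R,3R)-3-acetoxy-2-(4-acetoxy-3-methoxyphenyl)-5,7-dihydroxychroman-4-one | COc1cc([C@H]2Oc3cc(O)cc(O)c3C(=O)[C@@H]2OC(C)=O)ccc1OC(C)=O | intermediate
15 | 3-methylbut-2-en-1-ol | CC(C)=CCO | starting material
16 | (2R,3R)-3-acetoxy-2-(4-acetoxy-3-methoxyphenyl)-5-hydroxy-7-(3-methylbut-2-enyloxy)chroman-4-one | COc1cc([C@H]2Oc3cc(OCC=C(C)C)cc(O)c3C(=O)[C@@H]2OC(C)=O)ccc1OC(C)=O | intermediate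
17 | (2R,3R)-3,5-dihydroxy-2-(4-hydroxy-3-methoxyphenyl)-7-(3-methylbut-2-enyloxy)chroman-4-one | COc1cc([C@H]2Oc3cc(OCC=C(C)C)cc(O)c3C(=O)[C@@H]2O)ccc1O | target

**Step count**
Total steps: 9.
Longest linear sequence: 7 (steps 1, 2, 3, 4, 7, 8, 9). Steps 5 and 6 form the two-step branch to the diene.

**Steps most likely to fail**

1. Step 7 (Proposed new method).
   - What may go wrong: donation from O1 may leave the double bond too unreactive, so that the diene is consumed by adventitious hydrolysis or silyl transfer before it adds. Conjugate addition may be followed by β-elimination of O1, which opens ring C. Silylation of the sulfoxide oxygen by the ketene acetal may start a Pummerer-type process.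
   - Fallback (known chemistry, ring A bought instead of built), from 1 back to the route at 17. Compound 1 is condensed with commercial 2'-hydroxy-4',6'-bis(methoxymethoxy)acetophenone (KOH, EtOH, Claisen–Schmidt condensation, the aryl acetate being saponified in the same pot) to give (E)-2',4-dihydroxy-3-methoxy-4',6'-bis(methoxymethoxy)chalcone F1. MOMCl and NaH in DMF cap both free phenols to give (E)-3-methoxy-2',4,4',6'-tetrakis(methoxymethoxy)chalcone F2. Juliá–Colonna epoxidation (poly-L-leucine, urea–H2O2, DBU, THF) gives the (2R,3S)-epoxy ketone F3. HCl in MeOH at 45 °C removes the four MOM groups, and the freed 2'-OH opens the epoxide at the benzylic carbon (6-endo, inversion). The untouched α-carbon holds C3 and directs the trans closure, giving (2R,3R)-3'-O-methyltaxifolin F4. The 7-OH, para to the C4 carbonyl and the most acidic hydroxyl, is then alkylated with prenyl bromide (1 equiv) and K2CO3 in acetone at rt under argon to give 17.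

2. Step 2.
   - What may go wrong: slow enolization with competing oxidation of the electron-rich ring or of the benzylic position, and erosion of enantiopurity if the enol form opens reversibly at the C2–O1 bond in hot benzene.
   - Fallback (O-3 arrives with the diene instead of by oxidation of the ring), from 2 and 1 back to the route at 5. Pb(OAc)4 in CH2Cl2 oxidises the silyl enol ether of 2 to (E)-1-acetoxy-4-methoxybut-3-en-2-one F5. TMSOTf and Et3N give (1E,3Z)-4-acetoxy-1-methoxy-3-(trimethylsilyloxy)buta-1,3-diene F6. Hetero-Diels–Alder reaction of F6 with 1 follows, under a Zr(OtBu)4/3,3'-diiodo-BINOL/n-PrOH/H2O catalyst and then TFA. This catalyst type accepts 4-oxygenated 1-alkoxy-3-silyloxybutadienes with 2,3-cis selectivity, and the ligand antipode is chosen for Si-face attack. The product should be mainly (2R,3S)-3-acetoxy-2-(4-acetoxy-3-methoxyphenyl)-2,3-dihydro-4H-pyran-4-one F7. Its C3, α to the ketone, is equilibrated with catalytic DBU in CH2Cl2 to the trans isomer 5.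

3. Step 9.
   - What may go wrong: once the 4'-phenoxide is free, base may open ring C (quinone-methide or C3-enolate pathway) with loss of configuration at C2. Traces of oxygen may dehydrogenate C2–C3.
   - Fallback (deprotection in acid before the acid-sensitive prenyl ether exists), from 14 back to the route at 17. HCl in MeOH (from AcCl) at 40 °C transesterifies both acetates of 14 to give (2R,3R)-3'-O-methyltaxifolin F8, identical with F4. Its most acidic 7-OH is then alkylated with prenyl bromide (1 equiv) and K2CO3 in acetone at rt under argon to give 17.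

**Further compounds**
F1 | step 7 | (E)-2',4-dihydroxy-3-methoxy-4',6'-bis(methoxymethoxy)chalcone | COCOc1cc(O)c(C(=O)/C=C/c2ccc(O)c(OC)c2)c(OCOC)c1
F2 | step 7 | (E)-3-methoxy-2',4,4',6'-tetrakis(methoxymethoxy)chalcone | COCOc1cc(OCOC)c(C(=O)/C=C/c2ccc(OCOC)c(OC)c2)c(OCOC)c1
F3 | step 7 | [(2R,3S)-3-[3-methoxy-4-(methoxymethoxy)phenyl]oxiran-2-yl][2,4,6-tris(methoxymethoxy)phenyl]methanone | COc1cc([C@@H]2O[C@H]2C(=O)c3c(OCOC)cc(OCOC)cc3OCOC)ccc1OCOC
F4 | step 7 | (2R,3R)-3,5,7-trihydroxy-2-(4-hydroxy-3-methoxyphenyl)chroman-4-one (3'-O-methyltaxifolin) | COc1cc([C@H]2Oc3cc(O)cc(O)c3C(=O)[C@@H]2O)ccc1O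
F5 | step 2 | (E)-1-acetoxy-4-methoxybut-3-en-2-one | CO/C=C/C(=O)COC(C)=O
F6 | step 2 | (1E,3Z)-4-acetoxy-1-methoxy-3-(trimethylsilyloxy)buta-1,3-diene | CO/C=C/C(O[Si](C)(C)C)=C/OC(C)=O
F7 | step 2 | (2R,3S)-3-acetoxy-2-(4-acetoxy-3-methoxyphenyl)-2,3-dihydro-4H-pyran-4-one (2,3-cis) | COc1cc([C@H]2OC=CC(=O)[C@H]2OC(C)=O)ccc1OC(C)=O
F8 | step 9 | (2R,3R)-3,5,7-trihydroxy-2-(4-hydroxy-3-methoxyphenyl)chroman-4-one (identical with F4) | COc1cc([C@H]2Oc3cc(O)cc(O)c3C(=O)[C@@H]2O)ccc1O
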